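**Retrosynthetic overview**
1. Target 29 ⇐ hexabenzyl ether 28 by global hydrogenolysis; ring C (the pyranone) is the only ring made and is closed last, by a catalyst-controlled oxa-Michael addition on benzylidene β-keto ester 25, followed by loss of the ester.
2. Key C–C bond: C2–C3, made as the Cα=Cβ bond of 25 by a Knoevenagel-type aldol condensation of β-keto ester 23 (ring A fragment) with benzaldehyde 24 (ring B fragment); 23 comes from acetophenone 22 by Claisen-type C-acylation.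
3. Ring A: phloroacetophenone 14; the one free, hydrogen-bonded OH directs iodination to C3 (Negishi coupling with benzylzinc chloride 4 installs ring D), then the last free position C5 is iodinated (Negishi coupling installs the chain).
4. Chain (rings E, F, G): iterative Negishi coupling of benzylzinc chlorides with methyl 2-(benzyloxy)-5-bromobenzoate 6, each cycle followed by ester → CH2OH → CH2Cl.
5. Rings A, B, D, E, F, G are bought as benzene rings; benzyl ethers protect all six phenols to the end.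

Assumption: the sense of induction in step 20 is taken by analogy with related cinchona thiourea conjugate additions (quinidine-derived catalyst → 2S); if the CD spectrum of 28 shows the 2R series, the quinine-derived pseudoenantiomer is used instead under the same conditions.

Shorthand: ring D = benzyl ring on C8; rings E, F, G = chain rings counted outward from ring A. TB = 2-(benzyloxy)-5-{2-(benzyloxy)-5-[2-(benzyloxy)benzyl]benzyl}benzyl. SPhos = 2-dicyclohexylphosphino-2',6'-dimethoxybiphenyl. NIS = N-iodosuccinimide. MOM = methoxymethyl.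

**Route**

Step 1
Reactants: 1 2-(benzyloxy)benzaldehyde
Product: 2 [2-(benzyloxy)phenyl]methanol
Conditions: NaBH4, MeOH, 0 °C
Reagents that add atoms: none
Why: Borohydride reduction of an aryl aldehyde is clean and does not touch the benzyl ether.

Step 2
Reactants: 2 [2-(benzyloxy)phenyl]methanol
Product: 3 2-(benzyloxy)benzyl chloride
Conditions: SOCl2, CH2Cl2, 0 °C→rt, used at once
Reagents that add atoms: thionyl chloride ClS(Cl)=O
Why: Deoxychlorination of a benzylic alcohol through its chlorosulfite gives the chloride needed for zinc insertion.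

Step 3
Reactants: 3 2-(benzyloxy)benzyl chloride
Product: 4 [2-(benzyloxy)benzyl]zinc chloride (THF stock solution, kept under argon)
Conditions: Zn dust (1.5 equiv), LiCl (1.5 equiv), THF, 25 °C; decant from excess Zn; titrate with I2; one batch sized for steps 5 and 14
Reagents that add atoms: zinc [Zn]
Why: LiCl-mediated direct insertion of zinc into the benzylic C–Cl bond gives a benzylzinc chloride that is stable in THF solution for weeks and tolerates esters and ketones, so one titrated batch serves both couplings.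

Step 4
Reactants: 5 methyl 5-bromo-2-hydroxybenzoate
Product: 6 methyl 2-(benzyloxy)-5-bromobenzoate
Conditions: BnBr, K2CO3, DMF, 60 °C
Reagents that add atoms: benzyl bromide BrCc1ccccc1
Why: Williamson etherification of the salicylate phenol gives the building block used for rings F and E.

Step 5
Reactants: 4 [2-(benzyloxy)benzyl]zinc chloride; 6 methyl 2-(benzyloxy)-5-bromobenzoate
Product: 7 methyl 2-(benzyloxy)-5-[2-(benzyloxy)benzyl]benzoate
Conditions: 4 (1.3 equiv, THF solution), Pd(OAc)2 (2 mol %), SPhos (4 mol %), THF, 25→50 °C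
Reagents that add atoms: none
Why: Negishi cross-coupling of the ester-tolerant benzylzinc chloride with the aryl bromide forms the ring G–CH2–ring F link para to the ring F oxygen.

Step 6
Reactants: 7 methyl 2-(benzyloxy)-5-[2-(benzyloxy)benzyl]benzoate
Product: 8 {2-(benzyloxy)-5-[2-(benzyloxy)benzyl]phenyl}methanol
Conditions: LiAlH4, THF, 0 °C; H2O work-up
Reagents that add atoms: none
Why: LiAlH4 reduction of the ester gives the benzylic alcohol without affecting aryl benzyl ethers or the diarylmethane.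

Step 7
Reactants: 8 {2-(benzyloxy)-5-[2-(benzyloxy)benzyl]phenyl}methanol
Product: 9 2-(benzyloxy)-5-[2-(benzyloxy)benzyl]benzyl chloride
Conditions: SOCl2, CH2Cl2, 0 °C→rt, used at once
Reagents that add atoms: thionyl chloride ClS(Cl)=O
Why: Deoxychlorination as in step 2 gives the next zinc precursor.

Step 8
Reactants: 9 2-(benzyloxy)-5-[2-(benzyloxy)benzyl]benzyl chloride; 6 methyl 2-(benzyloxy)-5-bromobenzoate
Product: 11 methyl 2-(benzyloxy)-5-{2-(benzyloxy)-5-[2-(benzyloxy)benzyl]benzyl}benzoate, via benzylzinc chloride 10 (not isolated)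
Conditions: 9, Zn dust, LiCl, THF, 25 °C; decant; then 6, Pd(OAc)2 (2 mol %), SPhos (4 mol %), 25→50 °C
Reagents that add atoms: none
Why: A second zinc insertion and Negishi cross-coupling adds ring E with the same para-to-oxygen connectivity.

Step 9
Reactants: 11 methyl 2-(benzyloxy)-5-{2-(benzyloxy)-5-[2-(benzyloxy)benzyl]benzyl}benzoate
Product: 12 (2-(benzyloxy)-5-{2-(benzyloxy)-5-[2-(benzyloxy)benzyl]benzyl}phenyl)methanol
Conditions: LiAlH4, THF, 0 °C; H2O work-up
Reagents that add atoms: none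
Why: LiAlH4 ester reduction as in step 6.

Step 10
Reactants: 12 (2-(benzyloxy)-5-{2-(benzyloxy)-5-[2-(benzyloxy)benzyl]benzyl}phenyl)methanol
Product: 13 2-(benzyloxy)-5-{2-(benzyloxy)-5-[2-(benzyloxy)benzyl]benzyl}benzyl chloride (TB–Cl)
Conditions: SOCl2, CH2Cl2, 0 °C→rt, used at once
Reagents that add atoms: thionyl chloride ClS(Cl)=O
Why: Deoxychlorination as in step 2 gives the complete chain as a benzylic chloride.

Step 11
Reactants: 14 1-(2,4,6-trihydroxyphenyl)ethanone
Product: 15 1-[2,4-bis(benzyloxy)-6-hydroxyphenyl]ethanone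
Conditions: BnBr (2.1 equiv), K2CO3, DMF, rt
Reagents that add atoms: benzyl bromide BrCc1ccccc1
Why: Williamson etherification takes the 4-OH and one of the two equivalent ortho OH groups, after which the last OH is held in a hydrogen bond to the acetyl group and stays free.

Step 12
Reactants: 15 1-[2,4-bis(benzyloxy)-6-hydroxyphenyl]ethanone
Product: 16 1-[4,6-bis(benzyloxy)-2-hydroxy-3-iodophenyl]ethanone
Conditions: NIS (1.0 equiv), CH2Cl2, 0 °C→rt, dark
Reagents that add atoms: N-iodosuccinimide O=C1CCC(=O)N1I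
Why: Electrophilic aromatic iodination goes to C3, next to the free hydroxyl and less hindered than C5 between two benzyloxy groups, which places ring D beside the oxygen that becomes O1 (checked by NOE from H5 to both OCH2Ph groups).

Step 13
Reactants: 16 1-[4,6-bis(benzyloxy)-2-hydroxy-3-iodophenyl]ethanone
Product: 17 1-[4,6-bis(benzyloxy)-3-iodo-2-(methoxymethoxy)phenyl]ethanone
Conditions: NaH (1.1 equiv), MOMCl, DMF, 0 °C
Reagents that add atoms: chloromethyl methyl ether COCCl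
Why: O-alkylation of the sodium phenoxide masks the acidic OH for the organozinc steps with a group that is orthogonal to benzyl ethers.

Step 14
Reactants: 17 1-[4,6-bis(benzyloxy)-3-iodo-2-(methoxymethoxy)phenyl]ethanone; 4 [2-(benzyloxy)benzyl]zinc chloride
Product: 18 1-{4,6-bis(benzyloxy)-3-[2-(benzyloxy)benzyl]-2-(methoxymethoxy)phenyl}ethanone
Conditions: 4 (1.5 equiv, THF solution, re-titrated), Pd(OAc)2 (3 mol %), SPhos (6 mol %), THF, 50 °C
Reagents that add atoms: none
Why: Negishi cross-coupling of the ketone-tolerant benzylzinc chloride with the di-ortho-substituted aryl iodide, for which the bulky biaryl phosphine is suited, attaches ring D at C3.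

Step 15
Reactants: 18 1-{4,6-bis(benzyloxy)-3-[2-(benzyloxy)benzyl]-2-(methoxymethoxy)phenyl}ethanone
Product: 19 1-{4,6-bis(benzyloxy)-3-[2-(benzyloxy)benzyl]-5-iodo-2-(methoxymethoxy)phenyl}ethanone
Conditions: NIS (1.05 equiv), MeCN–CH2Cl2, 0 °C→rt, dark, no acid
Reagents that add atoms: N-iodosuccinimide O=C1CCC(=O)N1I
Why: Electrophilic aromatic iodination at the single free position of ring A, which is activated by two ortho and one para oxygen and so reacts far faster than the mono-oxygenated ring D.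

Step 16
Reactants: 19 1-{4,6-bis(benzyloxy)-3-[2-(benzyloxy)benzyl]-5-iodo-2-(methoxymethoxy)phenyl}ethanone; 13 TB–Cl
Product: 21 1-{4,6-bis(benzyloxy)-3-[2-(benzyloxy)benzyl]-2-(methoxymethoxy)-5-TB-phenyl}ethanone, via benzylzinc chloride 20 (not isolated)
Conditions: 13, Zn dust, LiCl, THF, 25 °C; decant; then 19, Pd(OAc)2 (5 mol %), SPhos (10 mol %), 50→60 °C
Reagents that add atoms: none
Why: Negishi cross-coupling joins the chain to C5 of ring A, a primary benzylzinc being a small enough partner for the iodide flanked by two benzyloxy groups.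

Step 17
Reactants: 21 1-{4,6-bis(benzyloxy)-3-[2-(benzyloxy)benzyl]-2-(methoxymethoxy)-5-TB-phenyl}ethanone
Product: 22 1-{4,6-bis(benzyloxy)-3-[2-(benzyloxy)benzyl]-2-hydroxy-5-TB-phenyl}ethanone
Conditions: HCl (cat., aq.), MeOH–THF, 45 °C
Reagents that add atoms: none
Why: Acid-catalysed acetal cleavage is fast for a MOM ether ortho to a carbonyl group and leaves benzyl aryl ethers and the ketone untouched.

Step 18
Reactants: 22 1-{4,6-bis(benzyloxy)-3-[2-(benzyloxy)benzyl]-2-hydroxy-5-TB-phenyl}ethanone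
Product: 23 tert-butyl 3-{4,6-bis(benzyloxy)-3-[2-(benzyloxy)benzyl]-2-hydroxy-5-TB-phenyl}-3-oxopropanoate
Conditions: LiN(SiMe3)2 (3.3 equiv), THF, −78 °C; Boc2O (1.05 equiv), −78→0 °C; AcOH quench
Reagents that add atoms: di-tert-butyl dicarbonate CC(C)(C)OC(=O)OC(=O)OC(C)(C)C
Why: Claisen-type C-acylation of the lithium phenoxide–enolate polyanion gives the β-keto ester (any aryl O-Boc carbonate formed passes its acyl group to the enolate carbon in a Baker–Venkataraman-type shift), and excess base holds the product as its enolate so it is acylated once.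

Step 19
Reactants: 23 tert-butyl 3-{4,6-bis(benzyloxy)-3-[2-(benzyloxy)benzyl]-2-hydroxy-5-TB-phenyl}-3-oxopropanoate; 24 benzaldehyde
Product: 25 tert-butyl 2-{4,6-bis(benzyloxy)-3-[2-(benzyloxy)benzyl]-2-hydroxy-5-TB-benzoyl}-3-phenylprop-2-enoate (E/Z mixture)
Conditions: piperidine (20 mol %), AcOH (20 mol %), 4 Å sieves, toluene, rt; quick chromatography
Reagents that add atoms: none
Why: Knoevenagel-type aldol condensation of the active methylene with benzaldehyde joins the ring B fragment to the ring A fragment and creates the C2–C3 bond of the flavanone, while the hydrogen-bonded phenol stays uncyclised at room temperature.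

Step 20
Reactants: 25 tert-butyl 2-{4,6-bis(benzyloxy)-3-[2-(benzyloxy)benzyl]-2-hydroxy-5-TB-benzoyl}-3-phenylprop-2-enoate
Product: 28 (2S)-5,7-bis(benzyloxy)-8-[2-(benzyloxy)benzyl]-6-TB-2-phenylchroman-4-one, via flavanone tert-butyl ester 26 (not isolated), via flavanone carboxylic acid 27 (not isolated)
Conditions: 1-[3,5-bis(trifluoromethyl)phenyl]-3-[(9R)-6'-methoxycinchonan-9-yl]thiourea (10 mol %), toluene, −25 °C; then TsOH·H2O (30 mol %), 80 °C
Reagents that add atoms: none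
Why: Intramolecular oxa-Michael addition under bifunctional cinchona thiourea catalysis (thiourea binds the β-keto ester, quinuclidine activates the phenol) closes ring C and sets C2 as S by face-selective attack of the phenol oxygen on the benzylidene carbon, and acid-mediated loss of isobutene and CO2 then removes the activating ester under non-basic conditions that do not reopen the ring.

Step 21
Reactants: 28 (2S)-5,7-bis(benzyloxy)-8-[2-(benzyloxy)benzyl]-6-TB-2-phenylchroman-4-one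
Product: 29 sarmentosumin B
Conditions: H2 (1 atm), Pd/C (10 wt %), THF–MeOH, rt, stopped at full debenzylation
Reagents that add atoms: none
Why: Hydrogenolysis of the six benzyl aryl ethers under neutral conditions leaves the hydrogen-bonded ketone, the diarylmethane links and the base-sensitive C2 stereocenter unchanged.

**Compound list**
1 | 2-(benzyloxy)benzaldehyde | O=Cc1ccccc1OCc1ccccc1 | starting material
2 | [2-(benzyloxy)phenyl]methanol | OCc1ccccc1OCc1ccccc1 | intermediate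
3 | 2-(benzyloxy)benzyl chloride | ClCc1ccccc1OCc1ccccc1 | intermediate
4 | [2-(benzyloxy)benzyl]zinc chloride (THF stock solution) | Cl[Zn]Cc1ccccc1OCc1ccccc1 | intermediate
5 | methyl 5-bromo-2-hydroxybenzoate | COC(=O)c1cc(Br)ccc1O | starting material
6 | methyl 2-(benzyloxy)-5-bromobenzoate | COC(=O)c1cc(Br)ccc1OCc1ccccc1 | intermediate
7 | methyl 2-(benzyloxy)-5-[2-(benzyloxy)benzyl]benzoate | COC(=O)c1cc(Cc2ccccc2OCc2ccccc2)ccc1OCc1ccccc1 | intermediate
8 | {2-(benzyloxy)-5-[2-(benzyloxy)benzyl]phenyl}methanol | OCc1cc(Cc2ccccc2OCc2ccccc2)ccc1OCc1ccccc1 | intermediate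
9 | 2-(benzyloxy)-5-[2-(benzyloxy)benzyl]benzyl chloride | ClCc1cc(Cc2ccccc2OCc2ccccc2)ccc1OCc1ccccc1 | intermediate
10 | {2-(benzyloxy)-5-[2-(benzyloxy)benzyl]benzyl}zinc chloride | Cl[Zn]Cc1cc(Cc2ccccc2OCc2ccccc2)ccc1OCc1ccccc1 | intermediate
11 | methyl 2-(benzyloxy)-5-{2-(benzyloxy)-5-[2-(benzyloxy)benzyl]benzyl}benzoate | COC(=O)c1cc(Cc2cc(Cc3ccccc3OCc3ccccc3)ccc2OCc2ccccc2)ccc1OCc1ccccc1 | intermediate
12 | (2-(benzyloxy)-5-{2-(benzyloxy)-5-[2-(benzyloxy)benzyl]benzyl}phenyl)methanol | OCc1cc(Cc2cc(Cc3ccccc3OCc3ccccc3)ccc2OCc2ccccc2)ccc1OCc1ccccc1 | intermediate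
13 | 2-(benzyloxy)-5-{2-(benzyloxy)-5-[2-(benzyloxy)benzyl]benzyl}benzyl chloride (TB–Cl) | ClCc1cc(Cc2cc(Cc3ccccc3OCc3ccccc3)ccc2OCc2ccccc2)ccc1OCc1ccccc1 | intermediate
14 | 1-(2,4,6-trihydroxyphenyl)ethanone | CC(=O)c1c(O)cc(O)cc1O | starting material
15 | 1-[2,4-bis(benzyloxy)-6-hydroxyphenyl]ethanone | CC(=O)c1c(O)cc(OCc2ccccc2)cc1OCc1ccccc1 | intermediate
16 | 1-[4,6-bis(benzyloxy)-2-hydroxy-3-iodophenyl]ethanone | CC(=O)c1c(O)c(I)c(OCc2ccccc2)cc1OCc1ccccc1 | intermediate
17 | 1-[4,6-bis(benzyloxy)-3-iodo-2-(methoxymethoxy)phenyl]ethanone | CC(=O)c1c(OCOC)c(I)c(OCc2ccccc2)cc1OCc1ccccc1 | intermediate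
18 | 1-{4,6-bis(benzyloxy)-3-[2-(benzyloxy)benzyl]-2-(methoxymethoxy)phenyl}ethanone | CC(=O)c1c(OCOC)c(Cc2ccccc2OCc2ccccc2)c(OCc2ccccc2)cc1OCc1ccccc1 | intermediate
19 | 1-{4,6-bis(benzyloxy)-3-[2-(benzyloxy)benzyl]-5-iodo-2-(methoxymethoxy)phenyl}ethanone | CC(=O)c1c(OCOC)c(Cc2ccccc2OCc2ccccc2)c(OCc2ccccc2)c(I)c1OCc1ccccc1 | intermediate
20 | (2-(benzyloxy)-5-{2-(benzyloxy)-5-[2-(benzyloxy)benzyl]benzyl}benzyl)zinc chloride | Cl[Zn]Cc1cc(Cc2cc(Cc3ccccc3OCc3ccccc3)ccc2OCc2ccccc2)ccc1OCc1ccccc1 | intermediate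
21 | 1-{4,6-bis(benzyloxy)-3-[2-(benzyloxy)benzyl]-2-(methoxymethoxy)-5-TB-phenyl}ethanone | CC(=O)c1c(OCOC)c(Cc2ccccc2OCc2ccccc2)c(OCc2ccccc2)c(Cc2cc(Cc3cc(Cc4ccccc4OCc4ccccc4)ccc3OCc3ccccc3)ccc2OCc2ccccc2)c1OCc1ccccc1 | intermediate
22 | 1-{4,6-bis(benzyloxy)-3-[2-(benzyloxy)benzyl]-2-hydroxy-5-TB-phenyl}ethanone | CC(=O)c1c(O)c(Cc2ccccc2OCc2ccccc2)c(OCc2ccccc2)c(Cc2cc(Cc3cc(Cc4ccccc4OCc4ccccc4)ccc3OCc3ccccc3)ccc2OCc2ccccc2)c1OCc1ccccc1 | intermediate
23 | tert-butyl 3-{4,6-bis(benzyloxy)-3-[2-(benzyloxy)benzyl]-2-hydroxy-5-TB-phenyl}-3-oxopropanoate | CC(C)(C)OC(=O)CC(=O)c1c(O)c(Cc2ccccc2OCc2ccccc2)c(OCc2ccccc2)c(Cc2cc(Cc3cc(Cc4ccccc4OCc4ccccc4)ccc3OCc3ccccc3)ccc2OCc2ccccc2)c1OCc1ccccc1 | intermediate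
24 | benzaldehyde | O=Cc1ccccc1 | starting material
25 | tert-butyl 2-{4,6-bis(benzyloxy)-3-[2-(benzyloxy)benzyl]-2-hydroxy-5-TB-benzoyl}-3-phenylprop-2-enoate (E/Z mixture, no stereocenter) | CC(C)(C)OC(=O)C(=Cc1ccccc1)C(=O)c1c(O)c(Cc2ccccc2OCc2ccccc2)c(OCc2ccccc2)c(Cc2cc(Cc3cc(Cc4ccccc4OCc4ccccc4)ccc3OCc3ccccc3)ccc2OCc2ccccc2)c1OCc1ccccc1 | intermediate
26 | tert-butyl (2S)-5,7-bis(benzyloxy)-8-[2-(benzyloxy)benzyl]-4-oxo-2-phenyl-6-TB-chromane-3-carboxylate (C3 epimers and enol) | O=C1C(C(=O)OC(C)(C)C)[C@@H](c2ccccc2)Oc2c(Cc3ccccc3OCc3ccccc3)c(OCc3ccccc3)c(Cc3cc(Cc4cc(Cc5ccccc5OCc5ccccc5)ccc4OCc4ccccc4)ccc3OCc3ccccc3)c(OCc3ccccc3)c21 | intermediate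
27 | (2S)-5,7-bis(benzyloxy)-8-[2-(benzyloxy)benzyl]-4-oxo-2-phenyl-6-TB-chromane-3-carboxylic acid (C3 epimers) | O=C1C(C(=O)O)[C@@H](c2ccccc2)Oc2c(Cc3ccccc3OCc3ccccc3)c(OCc3ccccc3)c(Cc3cc(Cc4cc(Cc5ccccc5OCc5ccccc5)ccc4OCc4ccccc4)ccc3OCc3ccccc3)c(OCc3ccccc3)c21 | intermediate
28 | (2S)-5,7-bis(benzyloxy)-8-[2-(benzyloxy)benzyl]-6-TB-2-phenylchroman-4-one | O=C1C[C@@H](c2ccccc2)Oc2c(Cc3ccccc3OCc3ccccc3)c(OCc3ccccc3)c(Cc3cc(Cc4cc(Cc5ccccc5OCc5ccccc5)ccc4OCc4ccccc4)ccc3OCc3ccccc3)c(OCc3ccccc3)c21 | intermediate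
29 | sarmentosumin B, (2S)-5,7-dihydroxy-8-(2-hydroxybenzyl)-6-{2-hydroxy-5-[2-hydroxy-5-(2-hydroxybenzyl)benzyl]benzyl}-2-phenylchroman-4-one | O=C1C[C@@H](c2ccccc2)Oc2c(Cc3ccccc3O)c(O)c(Cc3cc(Cc4cc(Cc5ccccc5O)ccc4O)ccc3O)c(O)c21 | target

**Totals**
Total step count: 21.
Longest linear sequence: 15 steps (1 → 29 through steps 1, 2, 3, 5, 6, 7, 8, 9, 10, 16, 17, 18, 19, 20, 21).

**Three steps most likely to fail**

Step 20 is the main risk. The thiourea-catalysed ring closure has not been proven on a hexasubstituted ring A, and the ee or the rate may be poor. The fallback sets out from 22 and 24 and comes back at 28. Claisen–Schmidt aldol condensation of 22 with 24 (KOH, EtOH–THF, rt) gives the 2'-hydroxychalcone F1. NaOAc in refluxing EtOH closes it to the racemic hexabenzyl flavanone F2. Kinetic resolution by transfer hydrogenation with RhCl(C5Me5)[(R,R)-TsNCH(Ph)CH(Ph)NH2] (HCO2H–Et3N, EtOAc, rt, stopped near 55 % conversion) follows. This catalyst family delivers the (R)-benzylic alcohol and hydride adds anti to the 2-phenyl group, so the 2R enantiomer is reduced to the cis-(2R,4R)-flavan-4-ol F3. Unreacted (2S)-28 is recovered by chromatography in high ee, at the cost of half the material.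

Step 16 is the second risk. Zinc insertion into the large chloride 13 may give Wurtz dimer, and the iodide between two benzyloxy groups may couple slowly. The fallback sets out from 13 and 19 and comes back at 21. Pd-catalysed borylation of 13 (B2pin2, Pd2(dba)3 with dba = dibenzylideneacetone, tris(4-methoxyphenyl)phosphine, KOAc, toluene, 50 °C) gives the benzylboronic pinacol ester F4, which can be purified and characterised. Suzuki–Miyaura coupling of F4 with 19 (Pd(OAc)2, SPhos, K3PO4, toluene–H2O, 80 °C) gives 21.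

Step 12 is the third risk. If iodination is not selective for C3, the two benzyl groups end up exchanged between C6 and C8. The fallback sets out from 14 and 3 and comes back at 18, and it needs no halogenation. C-Benzylation of the symmetric phloroacetophenone anion with 3 (KOH, MeOH–H2O, 0 °C→rt; C3 and C5 are equivalent) gives the mono-C-benzyl triol F5 in modest yield. BnBr (2 equiv) and K2CO3 in DMF then etherify the 4-OH and the less hindered ortho OH. The OH next to the new benzyl group stays hydrogen-bonded and free, giving the bis(benzyl ether) F6 (checked by NOE). NaH and MOMCl in DMF convert F6 into 18.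

**Further compounds**
F1 | step 20 | (E)-1-{4,6-bis(benzyloxy)-3-[2-(benzyloxy)benzyl]-2-hydroxy-5-TB-phenyl}-3-phenylprop-2-en-1-one | O=C(/C=C/c1ccccc1)c1c(O)c(Cc2ccccc2OCc2ccccc2)c(OCc2ccccc2)c(Cc2cc(Cc3cc(Cc4ccccc4OCc4ccccc4)ccc3OCc3ccccc3)ccc2OCc2ccccc2)c1OCc1ccccc1
F2 | step 20 | racemic 5,7-bis(benzyloxy)-8-[2-(benzyloxy)benzyl]-6-TB-2-phenylchroman-4-one | O=C1CC(c2ccccc2)Oc2c(Cc3ccccc3OCc3ccccc3)c(OCc3ccccc3)c(Cc3cc(Cc4cc(Cc5ccccc5OCc5ccccc5)ccc4OCc4ccccc4)ccc3OCc3ccccc3)c(OCc3ccccc3)c21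
F3 | step 20 | (2R,4R)-5,7-bis(benzyloxy)-8-[2-(benzyloxy)benzyl]-6-TB-2-phenylchroman-4-ol | O[C@@H]1C[C@H](c2ccccc2)Oc2c(Cc3ccccc3OCc3ccccc3)c(OCc3ccccc3)c(Cc3cc(Cc4cc(Cc5ccccc5OCc5ccccc5)ccc4OCc4ccccc4)ccc3OCc3ccccc3)c(OCc3ccccc3)c21
F4 | step 16 | 2-(2-(benzyloxy)-5-{2-(benzyloxy)-5-[2-(benzyloxy)benzyl]benzyl}benzyl)-4,4,5,5-tetramethyl-1,3,2-dioxaborolane | CC1(C)OB(Cc2cc(Cc3cc(Cc4ccccc4OCc4ccccc4)ccc3OCc3ccccc3)ccc2OCc2ccccc2)OC1(C)C
F5 | step 12 | 1-{3-[2-(benzyloxy)benzyl]-2,4,6-trihydroxyphenyl}ethanone | CC(=O)c1c(O)cc(O)c(Cc2ccccc2OCc2ccccc2)c1O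
F6 | step 12 | 1-{4,6-bis(benzyloxy)-3-[2-(benzyloxy)benzyl]-2-hydroxyphenyl}ethanone | CC(=O)c1c(O)c(Cc2ccccc2OCc2ccccc2)c(OCc2ccccc2)cc1OCc1ccccc1
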